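## Retrosynthetic overview

1. The chromane ring is formed last, by hetero-Diels–Alder addition of the o-quinone methide from 21 and 22 to the E-C4=C5 olefin of (1S,9R)-β-caryophyllene 20. The target's C1/C9 centres are the mirror image of the catalogue (1R,9S) terpene, so 20 has to be made.
2. 20 comes from nor-ketone 19 by Wittig methylenation, and 19 from Grob fragmentation of tricyclic diol monotosylate 17. A temporary C4–C8 bond (cyclopentane ring B) is cut to open the nine-membered ring with its E-olefin.
3. The tricycle comes from an intramolecular [2+2] photocycloaddition of spiro-butenolide 11, which closes cyclohexane ring A (C9–C1) and the cyclobutane (C10–C11) together. The lactone carbonyl carbon (C16) is a temporary atom, later lost as CO2.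
4. Enabling feature: C8, the carbon that ends as C=CH2, is bonded to cyclobutane carbon C9 and lies 1,5 to C4. Carried as an oxygenated spiro carbon, it turns the isolated C9=C10 vinyl into a lactone enoate, ties it through ring B to the prenyl-type C1=C11 olefin on C4, and later serves as the Grob alkoxide.
5. Ring order: B (desymmetrised 2-methylcyclopentane-1,3-dione) → butenolide → A plus cyclobutane (key step) → nine-membered ring (B opened) → chromane.

Key step: step 7

Remark: locants C1–C15 follow caryophyllane numbering (C1/C9 ring fusion, C10 cyclobutane CH2, C11 the CMe2 carbon, C4 the methyl-bearing carbon, C8 the methylidene-bearing carbon), and 2,4,6-trihydroxybenzene-1,3-dicarbaldehyde 21 is assumed to be purchasable.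

## Route

Step 1
Reactants: 1 2-methylcyclopentane-1,3-dione; 2 acrolein
Product: 3 3-(1-methyl-2,5-dioxocyclopentyl)propanal
Conditions: H2O, rt
Reagents that add atoms: none
Why: Michael addition of the acidic cyclic 1,3-dione to acrolein builds the future C4 quaternary carbon without added base, and no stereocentre arises because the two ring carbonyls are still equivalent.

Step 2
Reactants: 3 3-(1-methyl-2,5-dioxocyclopentyl)propanal
Product: 4 2-methyl-2-(4-methylpent-3-en-1-yl)cyclopentane-1,3-dione
Conditions: i-PrPPh3I, n-BuLi, THF, 0 °C; then 3, −78 °C to 0 °C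
Reagents that add atoms: isopropyltriphenylphosphonium iodide CC(C)[P+](c1ccccc1)(c1ccccc1)c1ccccc1.[I-]
Why: Wittig olefination, in which the non-stabilised ylide should take the unhindered aldehyde much faster than the two ring ketones flanking the quaternary carbon, installing the C1=C11 trisubstituted olefin.

Step 3
Reactants: 4 2-methyl-2-(4-methylpent-3-en-1-yl)cyclopentane-1,3-dione
Product: 5 (2S,3S)-3-hydroxy-2-methyl-2-(4-methylpent-3-en-1-yl)cyclopentan-1-one
Conditions: (R)-2-methyl-CBS-oxazaborolidine (0.2 equiv), catecholborane (1.1 equiv), toluene, −78 to −40 °C; MeOH quench, aqueous work-up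
Reagents that add atoms: none
Why: Corey–Bakshi–Shibata reduction used as a desymmetrisation: the catalyst fixes the carbinol as S and hydride should enter anti to the larger alkenyl chain, so the carbonyl that makes the quaternary carbon (future C4) 2S reacts; the 2R,3S diastereomer, which would lead into the antipodal series, is to be removed by chromatography.

Step 4
Reactants: 5 (2S,3S)-3-hydroxy-2-methyl-2-(4-methylpent-3-en-1-yl)cyclopentan-1-one
Product: 6 (2S,3S)-2-methyl-2-(4-methylpent-3-en-1-yl)-3-(triethylsilyloxy)cyclopentan-1-one
Conditions: Et3SiCl, imidazole, DMF, 0 °C to rt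
Reagents that add atoms: chlorotriethylsilane CC[Si](Cl)(CC)CC
Why: silylation gives a bulky, non-chelating ether that should shield the chain face of the remaining ketone and prevent alkoxide-directed delivery or retro-aldol opening in the next step.

Step 5
Reactants: 6 (2S,3S)-2-methyl-2-(4-methylpent-3-en-1-yl)-3-(triethylsilyloxy)cyclopentan-1-one; 7 ethyl propiolate
Product: 8 ethyl 3-[(1S,2S,3S)-1-hydroxy-2-methyl-2-(4-methylpent-3-en-1-yl)-3-(triethylsilyloxy)cyclopentyl]prop-2-ynoate
Conditions: 7, LiN(SiMe3)2, THF, −78 °C; then 6, −78 °C; aq. NH4Cl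
Reagents that add atoms: none
Why: 1,2-addition of a lithium alkynide to the ketone, expected from the methyl face (anti to the alkenyl chain and the silyloxy group), which sets C8 with its oxygen cis to the chain; the C8 epimer would lead to the antipode and must be removed if formed.

Step 6
Reactants: 8 ethyl 3-[(1S,2S,3S)-1-hydroxy-2-methyl-2-(4-methylpent-3-en-1-yl)-3-(triethylsilyloxy)cyclopentyl]prop-2-ynoate
Product: 11 (5S,6S,7S)-7-hydroxy-6-methyl-6-(4-methylpent-3-en-1-yl)-1-oxaspiro[4.4]non-3-en-2-one, via Z-enoate silyl ether 9 (not isolated), via silylated spirobutenolide 10 (not isolated)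
Conditions: H2 (1 atm), Pd/CaCO3 poisoned with Pb(OAc)2 (Lindlar catalyst), quinoline, EtOAc, rt; then pyridinium p-toluenesulfonate (cat.), MeOH, rt
Reagents that add atoms: none
Why: Lindlar semi-hydrogenation gives the Z-enoate, whose tertiary hydroxyl is placed to lactonise to the 2(5H)-furanone, and the same mild acid in methanol removes the silyl ether, while the trisubstituted olefin should not be touched by the poisoned catalyst.

Step 7
Reactants: 11 (5S,6S,7S)-7-hydroxy-6-methyl-6-(4-methylpent-3-en-1-yl)-1-oxaspiro[4.4]non-3-en-2-one
Product: 12 tetracyclic hydroxy lactone (photoadduct; ring B trans-fused to new ring A, γ-lactone and gem-dimethylcyclobutane both cis-fused to ring A on the O8 face)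
Conditions: hν (300 nm, Pyrex), acetone (solvent and triplet sensitiser), 5 mM, degassed, rt
Reagents that add atoms: none
Why: Acetone-sensitised excitation gives the butenolide triplet, whose β-carbon C9 adds to C1 of the tethered trisubstituted olefin, leaving the lactone-stabilised radical at C10 and the tertiary radical at C11, and after intersystem crossing C10–C11 bonding closes the cyclobutane; the closest known reaction type is the intramolecular [2+2] photocycloaddition of 2(5H)-furanones with olefins tethered at C-5. Ring A (C8–C9–C1–C2–C3–C4) closes 6-exo-trig by radical addition and the cyclobutane (C9–C10–C11–C1) by 1,4-biradical recombination. C9, C10 and C1 are controlled by the spiro carbon C8 and the quaternary C4: the chain on C4 can reach C9 only from the butenolide face on which C4 lies, the lactone ring keeps C10 syn to O8, and the four-membered ring therefore has to form on the O8 face of ring A with H9 and H1 cis, which fixes C1 as required for the target. The step needs straight rather than crossed regiochemistry, secured by the three-carbon tether (crossed closure would need a seven-membered ring) and by the radical stabilities at C10 and C11; it also needs the olefin to react with the excited lactone rather than with triplet acetone, which intramolecularity at high dilution should secure.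

Step 8
Reactants: 12 tetracyclic hydroxy lactone
Product: 14 tricyclic cis-diol (8-OH tertiary and 5-OH cis on ring B), via potassium hydroxy carboxylate 13 (not isolated)
Conditions: KOH (1.1 equiv), MeOH/H2O, 50 °C; evaporate; then 9-mesityl-10-phenylacridinium tetrafluoroborate (5 mol%), PhSSPh (10 mol%), CF3CH2OH, 450 nm LEDs, rt
Reagents that add atoms: none
Why: saponification opens the lactone and photoredox hydrodecarboxylation (single-electron oxidation of the carboxylate, loss of CO2, hydrogen-atom transfer from thiophenol to the secondary cyclobutyl radical) removes the temporary carbon C16 so that C10 becomes CH2; the acid is kept as its salt to prevent relactonisation, and no olefin is present for thiyl radicals to attack.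

Step 9
Reactants: 14 tricyclic cis-diol
Product: 15 tricyclic 8-hydroxy-5-ketone
Conditions: Dess–Martin periodinane, CH2Cl2, 0 °C to rt
Reagents that add atoms: none
Why: Dess–Martin oxidation takes only the secondary C5 hydroxyl (the C8 hydroxyl is tertiary) under non-basic conditions that should not trigger retro-aldol cleavage, and it erases the C5 centre so that it can be reset.

Step 10
Reactants: 15 tricyclic 8-hydroxy-5-ketone
Product: 16 tricyclic anti-diol (5-OH trans to 8-OH and cis to the C4 methyl)
Conditions: Me4NBH(OAc)3, MeCN/AcOH, −20 °C
Reagents that add atoms: none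
Why: hydroxyl-directed Saksena–Evans reduction, in which the C8 hydroxyl binds boron and delivers hydride to the C5 carbonyl on its own face, which is also the face anti to the axial C4 methyl, so the new hydroxyl should end up anti to O8 and cis to the methyl.

Step 11
Reactants: 16 tricyclic anti-diol
Product: 17 tricyclic 8-hydroxy-5-tosylate
Conditions: TsCl, pyridine, DMAP (cat.), 0 °C to rt
Reagents that add atoms: p-toluenesulfonyl chloride Cc1ccc(cc1)S(=O)(=O)Cl
Why: sulfonylation should be selective for the secondary hydroxyl because the tertiary C8 hydroxyl is too hindered, and no stereocentre changes.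

Step 12
Reactants: 17 tricyclic 8-hydroxy-5-tosylate
Product: 19 (1R,5E,9S)-6,10,10-trimethylbicyclo[7.2.0]undec-5-en-2-one, via cis-fused ketone 18 (not isolated)
Conditions: KOt-Bu, t-BuOH/THF, rt to 40 °C
Reagents that add atoms: none
Why: Grob fragmentation: in the trans-fused hydrindane the C5–OTs bond, cis to the C4 methyl, is antiperiplanar to the temporary C4–C8 bond, so the C8 alkoxide should expel tosylate with concerted cleavage of that bond to give the C8 ketone and, stereospecifically, the E-C4=C5 olefin of the nine-membered ring, after which the same base should epimerise the ketone α-carbon C9 from the cis- to the more stable trans-fused junction.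

Step 13
Reactants: 19 (1R,5E,9S)-6,10,10-trimethylbicyclo[7.2.0]undec-5-en-2-one
Product: 20 (1S,4E,9R)-4,11,11-trimethyl-8-methylidenebicyclo[7.2.0]undec-4-ene
Conditions: Ph3PCH3Br, KOt-Bu, THF, rt to 60 °C
Reagents that add atoms: methyltriphenylphosphonium bromide C[P+](c1ccccc1)(c1ccccc1)c1ccccc1.[Br-]
Why: Wittig methylenation of the medium-ring ketone installs C15, and C9 is already the thermodynamically preferred trans epimer, so the basic ylide should not scramble it.

Step 14
Reactants: 20 (1S,4E,9R)-4,11,11-trimethyl-8-methylidenebicyclo[7.2.0]undec-4-ene; 21 2,4,6-trihydroxybenzene-1,3-dicarbaldehyde; 22 benzaldehyde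
Product: 24 target CNP0253700.1, via o-quinone methide 23 (not isolated)
Conditions: H2O, 100 °C, sealed tube
Reagents that add atoms: none
Why: Knoevenagel condensation of 22 at the free ring position of 21 gives o-quinone methide 23, which should add as an inverse-demand heterodiene (hetero-Diels–Alder) to the strained E-C4=C5 olefin in preference to the exocyclic one: oxygen to the more substituted C4, suprafacially (trans ring fusion from the E-olefin), on the outer face of the dominant ring conformers (the face opposite to that attacked in the commercial enantiomer) and with the benzylidene phenyl turned away from the C4 methyl; the adduct of the other olefin face is to be separated.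

## Compound list

1 | 2-methylcyclopentane-1,3-dione | CC1C(=O)CCC1=O | starting material
2 | acrolein | C=CC=O | starting material
3 | 3-(1-methyl-2,5-dioxocyclopentyl)propanal | CC1(CCC=O)C(=O)CCC1=O | intermediate
4 | 2-methyl-2-(4-methylpent-3-en-1-yl)cyclopentane-1,3-dione | CC(C)=CCCC1(C)C(=O)CCC1=O | intermediate
5 | (2S,3S)-3-hydroxy-2-methyl-2-(4-methylpent-3-en-1-yl)cyclopentan-1-one (OH cis to the alkenyl chain) | CC(C)=CCC[C@@]1(C)[C@@H](O)CCC1=O | intermediate
6 | (2S,3S)-2-methyl-2-(4-methylpent-3-en-1-yl)-3-(triethylsilyloxy)cyclopentan-1-one | CC(C)=CCC[C@@]1(C)[C@@H](O[Si](CC)(CC)CC)CCC1=O | intermediate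
7 | ethyl propiolate | C#CC(=O)OCC | starting material
8 | ethyl 3-[(1S,2S,3S)-1-hydroxy-2-methyl-2-(4-methylpent-3-en-1-yl)-3-(triethylsilyloxy)cyclopentyl]prop-2-ynoate (tertiary OH cis to chain and silyloxy) | CCOC(=O)C#C[C@@]1(O)CC[C@H](O[Si](CC)(CC)CC)[C@]1(C)CCC=C(C)C | intermediate
9 | ethyl (Z)-3-[(1S,2S,3S)-1-hydroxy-2-methyl-2-(4-methylpent-3-en-1-yl)-3-(triethylsilyloxy)cyclopentyl]prop-2-enoate | CCOC(=O)/C=C\[C@@]1(O)CC[C@H](O[Si](CC)(CC)CC)[C@]1(C)CCC=C(C)C | intermediate (not isolated)
10 | (5S,6S,7S)-6-methyl-6-(4-methylpent-3-en-1-yl)-7-(triethylsilyloxy)-1-oxaspiro[4.4]non-3-en-2-one | O=C1C=C[C@@]2(O1)CC[C@H](O[Si](CC)(CC)CC)[C@]2(C)CCC=C(C)C | intermediate (not isolated)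
11 | (5S,6S,7S)-7-hydroxy-6-methyl-6-(4-methylpent-3-en-1-yl)-1-oxaspiro[4.4]non-3-en-2-one | O=C1C=C[C@@]2(O1)CC[C@H](O)[C@]2(C)CCC=C(C)C | intermediate
12 | tetracyclic hydroxy lactone: cyclopentane ring B trans-fused to cyclohexane ring A (O8 anti to the C4 methyl); γ-lactone O8–C16(=O)–C10 and cyclobutane C9–C10–C11–C1 cis-fused to ring A on the O8 face; 5-OH cis to O8 | O=C1O[C@]23CC[C@H](O)[C@]2(C)CC[C@H]4[C@@H]3[C@@H]1C4(C)C | intermediate
13 | potassium salt of the ring-opened hydroxy acid of 12 (carboxylate on C10) | O[C@]12CC[C@H](O)[C@]1(C)CC[C@H]3[C@@H]2[C@@H](C(=O)[O-])C3(C)C.[K+] | intermediate (not isolated)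
14 | tricyclic cis-diol: 8-OH and 5-OH cis, 8-OH trans to the C4 methyl, cyclobutane cis-fused to ring A on the O8 face | O[C@]12CC[C@H](O)[C@]1(C)CC[C@H]3[C@@H]2CC3(C)C | intermediate
15 | tricyclic 8-hydroxy-5-ketone | O[C@]12CCC(=O)[C@]1(C)CC[C@H]3[C@@H]2CC3(C)C | intermediate
16 | tricyclic anti-diol: 5-OH trans to 8-OH, cis to the C4 methyl | O[C@]12CC[C@@H](O)[C@]1(C)CC[C@H]3[C@@H]2CC3(C)C | intermediate
17 | 5-O-tosylate of 16 | O[C@]12CC[C@@H](OS(=O)(=O)c3ccc(C)cc3)[C@]1(C)CC[C@H]4[C@@H]2CC4(C)C | intermediate
18 | (1S,5E,9S)-6,10,10-trimethylbicyclo[7.2.0]undec-5-en-2-one (cis-fused) | C/C1=C\CCC(=O)[C@H]2CC([C@H]2CC1)(C)C | intermediate (not isolated)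
19 | (1R,5E,9S)-6,10,10-trimethylbicyclo[7.2.0]undec-5-en-2-one (trans-fused) | C/C1=C\CCC(=O)[C@@H]2CC([C@H]2CC1)(C)C | intermediate
20 | (1S,4E,9R)-4,11,11-trimethyl-8-methylidenebicyclo[7.2.0]undec-4-ene, (1S,9R)-β-caryophyllene | C/C1=C\CCC(=C)[C@@H]2CC([C@H]2CC1)(C)C | intermediate
21 | 2,4,6-trihydroxybenzene-1,3-dicarbaldehyde | O=Cc1c(O)cc(O)c(C=O)c1O | starting material
22 | benzaldehyde | O=Cc1ccccc1 | starting material
23 | o-quinone methide: 5-benzylidene-2,4-dihydroxy-6-oxocyclohexa-1,3-diene-1,3-dicarbaldehyde | O=CC1=C(O)C(C=O)=C(O)C(=Cc2ccccc2)C1=O | intermediate (not isolated)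
24 | target CNP0253700.1 | C=C1CC[C@@H]2[C@@H](c3ccccc3)c3c(O)c(C=O)c(O)c(C=O)c3O[C@@]2(C)CC[C@H]2[C@H]1CC2(C)C | target

Total step count: 14. Longest linear sequence: 14 steps (from 1; 7, 21 and 22 enter as single-step partners).

## Steps most likely to fail

1. Step 7. The trans-fused six-membered closure from the excited lactone may be slower than triplet decay, or triplet acetone may instead form an oxetane with the electron-rich olefin.

2. Step 8. The hydroxy acid may relactonise before it is oxidised, or hydrogen-atom transfer to the cyclobutyl radical may be incomplete, returning 12 or giving olefinic by-products. The fallback sets out from 12 and returns at 14. i-Bu2AlH (CH2Cl2, −78 °C) reduces the lactone to lactol F1, and RhCl(PPh3)3 (1.1 equiv, xylene, 130 °C) decarbonylates the open hydroxy-aldehyde tautomer to 14, a reductive excision in place of the radical decarboxylation.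

3. Step 14. The o-quinone methide may be consumed by water or by a second phenol faster than it meets the lipophilic terpene, and at 100 °C addition to the other olefin face would erode diastereoselectivity. The fallback sets out from 21 and returns at 24. Compounds 21 and 22 are condensed with benzenesulfinic acid (HCO2H/H2O, rt) to the isolable sulfone F2. Treating F2 with 20 and K2CO3 (CH2Cl2, 0 °C to rt) should release 23 by sulfinate elimination under anhydrous conditions at ambient temperature, and cycloaddition then gives 24.

## Further compounds

F1 | step 8 | lactol of 12 | OC1O[C@]23CC[C@H](O)[C@]2(C)CC[C@H]4[C@@H]3[C@@H]1C4(C)C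
F2 | step 14 | 2,4,6-trihydroxy-5-[phenyl(phenylsulfonyl)methyl]benzene-1,3-dicarbaldehyde | O=Cc1c(O)c(C=O)c(O)c(C(c2ccccc2)S(=O)(=O)c2ccccc2)c1O
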